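## The problem

Compound 23 is a 1,1-diarylalkane. Two fully substituted phloroglucinol rings are joined only through one sp3 carbon (the bridge), which also carries a hydrogen and a 5-methylhexyl chain (C1 to C6), so no ring has to be closed. Ring A carries the (R)-2-methylbutanoyl group and ring B the isobutyryl group; otherwise the rings are identical (bridge, three hydroxyls, one prenyl, one acyl, in the same order round the ring). There are two stereocentres, the bridge carbon (R) and the α-carbon of the ring A acyl group (R). They are eight bonds apart and cannot direct each other, so the acyl centre is bought and the bridge must be set by a chiral reagent. The bridge is stereogenic only because one acyl group ends in ethyl where the other ends in methyl. The real task is therefore to tell two all but enantiotopic rings apart at a stage where they still differ in something a catalyst can sense. The prenyl groups will not survive hydrogenation, BBr3 or strong acid, the acyl α-centre can enolise, and the free bis-phloroglucinol is open to oxidation and to acid- or base-induced ionisation of a bridge–aryl bond (quinone methide), which would scramble the bridge. The enabling feature is that the bridge carbon, chain C1, chain C2 and the oxygen on the ring B carbon next to the bridge map onto C4, C3, C2 and O1 of a 4-aryl-3,4-dihydrocoumarin. In that lactone ring B is fused and ring A is a twisted substituent, the bridge C–H bond can be made by conjugate hydride addition, the carbonyl is the future chain C2, and the ring oxygen later appears as the only free phenol.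

## Retrosynthesis

**23 to 21 and 22.** The two aryl–CH2 bonds of the prenyl groups are cut first. Prenyl groups tolerate none of the earlier chemistry (H2, light, AlCl3, BBr3), so they must come last. Hexaphenol 21 has exactly one unsubstituted carbon on each ring, so regiochemistry is not a question. The forward reaction must C-alkylate each ring once with prenyl bromide 22 without O-alkylation or a second, dearomatising alkylation.

**21 to 20.** Five O–CH3 bonds are cut. Methyl ethers are the one phenol protection that survives POCl3, palladium, copper hydride, aluminium hydride, an ylide, hydrogenation, 254 nm light and AlCl3. The forward reaction (BBr3) must leave the acyl α-centre and the bridge untouched. Having both rings acylated at that stage lowers their tendency to ionise at the bridge.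

**20 to 17 and 19 (from acid 18).** The ring A aryl–C(O) bond is cut. In 17 ring A is a 1,3,5-trimethoxyarene with two equivalent free carbons, while the single free carbon of ring B is deactivated by the ketone already there. A cold Friedel–Crafts acylation should therefore choose ring A and can give only one product. Acylating before demethylation rather than after keeps the chiral acid chloride 19 away from a hot Lewis-acidic polyphenol.

**17 to 16, then 16 to 14 and 15.** The ring B aryl–C(O) bond is traced back to an O–acyl bond. Phenol 14 has one hydroxyl, on ring B, so isobutyryl chloride 15 can only give ester 16. A photo-Fries shift then moves the acyl group within its own solvent cage to the ortho carbon. A Lewis acid Fries reaction is rejected because a free acylium ion would prefer the more electron-rich ring A, which would lead to the wrong stereoisomer of 23. This step converts the OH/OMe difference between the rings into the acyl difference of the target.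

**14 to 13, then 13 to 9 and 11 (from bromide 10 via ylide 12).** The chain C2–C3 bond is cut as an alkene. Lactol 9 is a masked aldehyde at chain C2, and a Wittig reaction with the ylide from 1-bromo-3-methylbutane adds the remaining five carbons and releases the ring B phenol in the same step. Alkylating a two-carbon alcohol derivative instead would need a phenol protecting group, since the free phenol would close a chroman.

**9 to 8.** Only the oxidation level changes; the lactone is half-reduced.

**8 to 6 (via 7).** The bridge C–H bond is cut. Coumarin 6 is flat, achiral and free of sensitive groups. The forward reaction must deliver hydride to one face of a hindered C4, which is asked of a chiral bisphosphine copper hydride.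

**6 to 4 and 5; 4 to 3; 3 to 1 and 2.** The C4–aryl bond is cut as a Suzuki–Miyaura coupling of enol tosylate 4 with boronic acid 5. Tosylate 4 comes from 4-hydroxycoumarin 3, which is the condensation product of 3,5-dimethoxyphenol 1 and malonic acid 2. All ring carbons of both arenes are bought.

## Roads not taken

**Alternative 1:** Ring B would be built rather than bought. Two ring bonds are cut so that the phenol A1 arises from a siloxyalkyne A2, which already holds the bridge stereocentre, ring A and the chain, and from 3-ethoxycyclobut-2-en-1-one A3.
- Forward step: heating opens A3 to a vinylketene, which adds to the alkyne of A2; a second four-electron opening, a six-electron closure and tautomerisation give A1 (a Danheiser benzannulation).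
- Merits: the regiochemistry is fixed by the pericyclic sequence. Ring B emerges with three different oxygen functions (OH, silyl ether, ethyl ether), which would allow ground-state, regiocontrolled acylation of ring B.
- Weak points: the step does not create the stereocentre. A2 must already be enantiopure at a propargylic, benzylic carbon next to a di-ortho-methoxy arene, which is the original problem moved to a less convenient substrate. A2 also takes several steps to make, and the oxygen differentiation is wasted because all three end as hydroxyls.
- Comparison: Alternative 1 is better at directing the ring B acyl group and would avoid the photochemical step. The chosen plan sets against this a catalytic creation of the stereocentre on a simple lactone, two purchased rings and a shorter sequence.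

**Alternative 2:** The bridge–C1 bond would be made last. A racemic diaryl carbinol A5, with both rings fully substituted and ring B as its tris(methoxymethyl) ether, would be ionised to the ring A ortho-quinone methide. A chiral copper catalyst (Cu(OTf)2 with a phosphoramidite) would then add the alkyl group of bis(5-methylhexyl)zinc A6 to give A4, one deprotection from the target.
- Merits: it is the most convergent plan and is stereoconvergent. The acyl and prenyl groups are installed on monomers by routine chemistry, so the late double prenylation and the photo-Fries step of the chosen route are not needed. In step economy it is clearly better if it works.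
- Weak points: the methide carbon lies between two hexasubstituted rings. The catalyst must choose a face of a methide whose substituent is almost a copy of the ring it sits on. Three phenols, two enolisable ketones (one the acyl stereocentre) and two prenyl groups are exposed to a dialkylzinc and a Lewis acid. Enantioselective addition of sp3 alkyl groups to such methides has little precedent. The final acidic removal of the acetals from A4 threatens chroman formation and bridge ionisation.
- Comparison: the chosen plan sets against the shorter count a stereo-determining step of a known class, run on a substrate in which the two rings are constitutionally different and no sensitive group is present.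

**Alternative 3:** The stereocentre would be created by acylating one of two enantiotopic rings. The prochiral bis-phenol A8 would be treated with an isobutyryl donor and a chiral nucleophilic acyl-transfer catalyst to give the mono-ester A7.
- Merits: A8 is achiral and short to make. O-Methylation of A7 would give compound 16 of the chosen route directly, several steps earlier than the lactone sequence reaches it. In step count this road is the better one.
- Weak points: the catalyst must distinguish two phenols related by a mirror plane through a CH(alkyl) carbon, both flanked by the bulky bridge. Double acylation competes. A7 keeps a free phenol on ring A next to the ester on ring B, and transfer of the acyl group between these two oxygens turns A7 into its enantiomer, so the product can racemise by itself. The condensation that would make A8 from 3,5-dimethoxyphenol also has an ortho/para regiochemistry problem.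
- Comparison: the chosen plan sets against the shorter count a known asymmetric reaction class and a ring distinction that is fixed covalently in a lactone and cannot be lost by acyl migration.

Key step: step 4

Assumption: (S)-DTBM-SEGPHOS is taken as the ligand antipode that gives (4S)-8; the sense is to be checked on the first run and the (R)-ligand is used instead if it proves opposite.

Remark: the bridge descriptor alternates along the route (S in 7, 8, 9 and 16; R in 13, 14, 17, 20, 21 and 23) only because ring priorities change; the spatial arrangement set in step 4 is the same throughout.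

## Route

Step 1
Reactants: 1 3,5-dimethoxyphenol; 2 malonic acid
Product: 3 4-hydroxy-5,7-dimethoxy-2H-chromen-2-one
Conditions: ZnCl2 (3 equiv), POCl3, 65 °C; ice-water
Reagents that add atoms: none
Why: Pechmann-type condensation: O-acylation of the phenol by activated malonic acid and intramolecular Friedel–Crafts acylation ortho to the oxygen; the two ortho positions of 1 are equivalent, so only one coumarin can form.

Step 2
Reactants: 3 4-hydroxy-5,7-dimethoxy-2H-chromen-2-one
Product: 4 5,7-dimethoxy-2-oxo-2H-chromen-4-yl 4-methylbenzenesulfonate
Conditions: TsCl (1.2 equiv), Et3N (1.5 equiv), CH2Cl2, 0 °C to rt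
Reagents that add atoms: p-toluenesulfonyl chloride, Cc1ccc(cc1)S(=O)(=O)Cl
Why: O-sulfonylation of the acidic vinylogous acid; the enol tosylate is a stable electrophile for cross-coupling.

Step 3
Reactants: 4 5,7-dimethoxy-2-oxo-2H-chromen-4-yl 4-methylbenzenesulfonate; 5 (2,4,6-trimethoxyphenyl)boronic acid
Product: 6 5,7-dimethoxy-4-(2,4,6-trimethoxyphenyl)-2H-chromen-2-one
Conditions: Pd(OAc)2 (5 mol %), SPhos (10 mol %), K3PO4 (3 equiv), toluene/H2O (10:1), 80 °C; dilute HCl work-up
Reagents that add atoms: none
Why: Suzuki–Miyaura coupling; zerovalent palladium inserts readily into the activated C4–O bond of the enol tosylate, and the electron-rich biaryl phosphine is chosen so that transmetalation of the di-ortho-substituted boronic acid outruns its protodeboronation.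

Step 4
Reactants: 6 5,7-dimethoxy-4-(2,4,6-trimethoxyphenyl)-2H-chromen-2-one
Product: 8 (4S)-5,7-dimethoxy-4-(2,4,6-trimethoxyphenyl)chroman-2-one, via silyl ketene acetal 7 (not isolated)
Conditions: Cu(OAc)2·H2O (5 mol %), (S)-DTBM-SEGPHOS (5.5 mol %), (EtO)2MeSiH (3 equiv), toluene, rt to 40 °C; then 1 M HCl, THF, 0 °C
Reagents that add atoms: none
Why: The silane reduces divalent copper acetate to a bisphosphine-ligated monovalent copper hydride, which adds across C3=C4 so that hydride goes to C4 and copper to the enolate; exchange with Si–H gives silyl ketene acetal 7 and returns the copper hydride, and dilute acid hydrolyses 7 to lactone 8. The closest known reaction type is the copper hydride-catalysed asymmetric 1,4-reduction of β,β-disubstituted enoates and 4-substituted coumarins. No ring closes and no skeletal bond forms; the only new bond is the bridge C–H. The C4 stereocentre is under catalyst control: the chiral bisphosphine chooses the face of an enoate whose geometry is locked by the lactone. The step needs 1,4- over 1,2-selectivity, which ligated copper hydride shows for enoates and which is protected further because the product rests as 7 until work-up. It also needs facial selectivity, and here the lactone makes the two C4 substituents different in kind, the coplanar fused ring B and the perpendicular ring A. The two ortho-methoxy groups of ring A shield both faces equally, so they should slow the reaction without biasing it. If the enantiomeric purity falls short, 8 should be amenable to enrichment by crystallisation.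

Step 5
Reactants: 8 (4S)-5,7-dimethoxy-4-(2,4,6-trimethoxyphenyl)chroman-2-one
Product: 9 (4S)-5,7-dimethoxy-4-(2,4,6-trimethoxyphenyl)chroman-2-ol (both C2 epimers)
Conditions: i-Bu2AlH (1.2 equiv), CH2Cl2, −78 °C; aq. potassium sodium tartrate
Reagents that add atoms: none
Why: Partial reduction of an aryl lactone stops at the aluminium hemiacetal at low temperature and gives the lactol on work-up; C4 is not involved and the new C2 centre disappears in step 7.

Step 6
Reactants: 10 1-bromo-3-methylbutane
Product: 11 (3-methylbutyl)triphenylphosphonium bromide
Conditions: PPh3 (1.0 equiv), toluene, reflux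
Reagents that add atoms: triphenylphosphine, c1ccc(cc1)P(c1ccccc1)c1ccccc1
Why: SN2 quaternisation of triphenylphosphine by a primary alkyl bromide.

Step 7
Reactants: 9 (4S)-5,7-dimethoxy-4-(2,4,6-trimethoxyphenyl)chroman-2-ol; 11 (3-methylbutyl)triphenylphosphonium bromide
Product: 13 3,5-dimethoxy-2-[(1R,3Z)-6-methyl-1-(2,4,6-trimethoxyphenyl)hept-3-en-1-yl]phenol, via phosphorus ylide 12 (not isolated)
Conditions: 11 (3 equiv), KN(SiMe3)2 (2.9 equiv), THF, 0 °C; then 9, −78 °C to rt; aq. NH4Cl
Reagents that add atoms: none
Why: Wittig olefination of the open hydroxy-aldehyde form of the lactol with an unstabilised ylide, used in excess to allow for the phenoxide; the alkene geometry (expected mainly Z) is irrelevant because the alkene is reduced next, and the ring B oxygen is released as the only phenol in the molecule.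

Step 8
Reactants: 13 3,5-dimethoxy-2-[(1R,3Z)-6-methyl-1-(2,4,6-trimethoxyphenyl)hept-3-en-1-yl]phenol
Product: 14 3,5-dimethoxy-2-[(1R)-6-methyl-1-(2,4,6-trimethoxyphenyl)heptyl]phenol
Conditions: H2 (1 atm), Pd/C (10 wt %), EtOAc, rt
Reagents that add atoms: none
Why: Catalytic hydrogenation of a disubstituted alkene; aryl ethers, the phenol and the diarylmethine C–H are inert under these conditions.

Step 9
Reactants: 14 3,5-dimethoxy-2-[(1R)-6-methyl-1-(2,4,6-trimethoxyphenyl)heptyl]phenol; 15 2-methylpropanoyl chloride
Product: 16 3,5-dimethoxy-2-[(1S)-6-methyl-1-(2,4,6-trimethoxyphenyl)heptyl]phenyl 2-methylpropanoate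
Conditions: Et3N (2 equiv), DMAP (0.1 equiv), CH2Cl2, 0 °C to rt
Reagents that add atoms: none
Why: DMAP-catalysed esterification of the single free phenol; ring A has no hydroxyl, so the isobutyryl group is placed on ring B without a selectivity problem.

Step 10
Reactants: 16 3,5-dimethoxy-2-[(1S)-6-methyl-1-(2,4,6-trimethoxyphenyl)heptyl]phenyl 2-methylpropanoate
Product: 17 1-{2-hydroxy-4,6-dimethoxy-3-[(1R)-6-methyl-1-(2,4,6-trimethoxyphenyl)heptyl]phenyl}-2-methylpropan-1-one
Conditions: hν (254 nm, low-pressure mercury lamp, quartz), degassed cyclohexane (dilute), rt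
Reagents that add atoms: none
Why: Photo-Fries rearrangement: homolysis of the ArO–acyl bond gives a caged phenoxyl/acyl radical pair that recombines at the free ortho carbon and tautomerises to the hydrogen-bonded ortho-hydroxy ketone; the acyl radical stays in the cage of its own ring, so it cannot reach ring A, and the bridge is not touched.

Step 11
Reactants: 18 (2R)-2-methylbutanoic acid
Product: 19 (2R)-2-methylbutanoyl chloride
Conditions: (COCl)2 (1.2 equiv), DMF (cat.), CH2Cl2, 0 °C to rt; evaporate, use crude
Reagents that add atoms: oxalyl chloride, O=C(Cl)C(=O)Cl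
Why: Acid chloride formation through a Vilsmeier-type chloroiminium salt under base-free conditions, which avoids ketene formation and so keeps the α-stereocentre.

Step 12
Reactants: 17 1-{2-hydroxy-4,6-dimethoxy-3-[(1R)-6-methyl-1-(2,4,6-trimethoxyphenyl)heptyl]phenyl}-2-methylpropan-1-one; 19 (2R)-2-methylbutanoyl chloride
Product: 20 (2R)-1-{3-[(1R)-1-[2-hydroxy-4,6-dimethoxy-3-(2-methylpropanoyl)phenyl]-6-methylheptyl]-2,4,6-trimethoxyphenyl}-2-methylbutan-1-one
Conditions: AlCl3 (2.5 equiv), CH2Cl2, −20 to 0 °C; ice/1 M HCl
Reagents that add atoms: none
Why: Friedel–Crafts acylation of a 1,3,5-trimethoxyarene; ring A has three undisturbed donors and two equivalent free carbons, whereas the one free carbon of ring B is deactivated by its ketone and the aluminium chelate of the ortho-hydroxy ketone, and the low temperature is chosen so that the acylium ion is consumed before its α-centre can epimerise.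

Step 13
Reactants: 20 (2R)-1-{3-[(1R)-1-[2-hydroxy-4,6-dimethoxy-3-(2-methylpropanoyl)phenyl]-6-methylheptyl]-2,4,6-trimethoxyphenyl}-2-methylbutan-1-one
Product: 21 (2R)-1-{2,4,6-trihydroxy-3-[(1R)-6-methyl-1-[2,4,6-trihydroxy-3-(2-methylpropanoyl)phenyl]heptyl]phenyl}-2-methylbutan-1-one
Conditions: BBr3 (12 equiv), CH2Cl2, −78 °C to rt; MeOH then H2O, 0 °C
Reagents that add atoms: none
Why: Lewis acid cleavage of aryl methyl ethers by BBr3 (bromide attacks the O-methyl group of the boron-bound ether); the ketones assist cleavage of their ortho ethers by chelation, and no prenyl group is present yet.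

Step 14
Reactants: 21 (2R)-1-{2,4,6-trihydroxy-3-[(1R)-6-methyl-1-[2,4,6-trihydroxy-3-(2-methylpropanoyl)phenyl]heptyl]phenyl}-2-methylbutan-1-one; 22 1-bromo-3-methylbut-2-ene
Product: 23 (2R)-1-{2,4,6-trihydroxy-3-[(1R)-6-methyl-1-[2,4,6-trihydroxy-3-(3-methylbut-2-enyl)-5-(2-methylpropanoyl)phenyl]heptyl]-5-(3-methylbut-2-enyl)phenyl}-2-methylbutan-1-one
Conditions: KOH (10 % aq.), 0 °C, Ar; 22 (2.2 equiv); then 1 M HCl
Reagents that add atoms: none
Why: C-alkylation of acylphloroglucinol phenoxides (vinylogous enolates) by an allylic bromide in water, the classical C-prenylation of this compound class; each ring has one unsubstituted nucleophilic carbon left, and limiting the bromide and the temperature should keep O-alkylation and a second, dearomatising alkylation down.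

## Compound list

1 | 3,5-dimethoxyphenol | COc1cc(O)cc(OC)c1 | starting material
2 | malonic acid | OC(=O)CC(=O)O | starting material
3 | 4-hydroxy-5,7-dimethoxy-2H-chromen-2-one | COc1cc(OC)c2C(O)=CC(=O)Oc2c1 | intermediate
4 | 5,7-dimethoxy-2-oxo-2H-chromen-4-yl 4-methylbenzenesulfonate | COc1cc(OC)c2C(OS(=O)(=O)c3ccc(C)cc3)=CC(=O)Oc2c1 | intermediate
5 | (2,4,6-trimethoxyphenyl)boronic acid | COc1cc(OC)c(B(O)O)c(OC)c1 | starting material
6 | 5,7-dimethoxy-4-(2,4,6-trimethoxyphenyl)-2H-chromen-2-one | COc1cc(OC)cc(OC)c1C1=CC(=O)Oc2cc(OC)cc(OC)c21 | intermediate
7 | (4S)-2-{[diethoxy(methyl)silyl]oxy}-5,7-dimethoxy-4-(2,4,6-trimethoxyphenyl)-4H-chromene | COc1cc(OC)cc(OC)c1[C@@H]1C=C(O[Si](C)(OCC)OCC)Oc2cc(OC)cc(OC)c12 | intermediate (not isolated)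
8 | (4S)-5,7-dimethoxy-4-(2,4,6-trimethoxyphenyl)chroman-2-one | COc1cc(OC)cc(OC)c1[C@H](CC(=O)O2)c1c2cc(OC)cc1OC | intermediate
9 | (4S)-5,7-dimethoxy-4-(2,4,6-trimethoxyphenyl)chroman-2-ol, both C2 epimers | COc1cc(OC)cc(OC)c1[C@H](CC(O)O2)c1c2cc(OC)cc1OC | intermediate
10 | 1-bromo-3-methylbutane | CC(C)CCBr | starting material
11 | (3-methylbutyl)triphenylphosphonium bromide | CC(C)CC[P+](c1ccccc1)(c1ccccc1)c1ccccc1.[Br-] | intermediate
12 | (3-methylbutylidene)triphenylphosphorane | CC(C)CC=P(c1ccccc1)(c1ccccc1)c1ccccc1 | intermediate (not isolated)
13 | 3,5-dimethoxy-2-[(1R,3Z)-6-methyl-1-(2,4,6-trimethoxyphenyl)hept-3-en-1-yl]phenol | COc1cc(OC)cc(OC)c1[C@H](C/C=C\CC(C)C)c1c(O)cc(OC)cc1OC | intermediate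
14 | 3,5-dimethoxy-2-[(1R)-6-methyl-1-(2,4,6-trimethoxyphenyl)heptyl]phenol | COc1cc(OC)cc(OC)c1[C@H](CCCCC(C)C)c1c(O)cc(OC)cc1OC | intermediate
15 | 2-methylpropanoyl chloride | CC(C)C(=O)Cl | starting material
16 | 3,5-dimethoxy-2-[(1S)-6-methyl-1-(2,4,6-trimethoxyphenyl)heptyl]phenyl 2-methylpropanoate | COc1cc(OC)cc(OC)c1[C@H](CCCCC(C)C)c1c(OC(=O)C(C)C)cc(OC)cc1OC | intermediate
17 | 1-{2-hydroxy-4,6-dimethoxy-3-[(1R)-6-methyl-1-(2,4,6-trimethoxyphenyl)heptyl]phenyl}-2-methylpropan-1-one | COc1cc(OC)cc(OC)c1[C@H](CCCCC(C)C)c1c(O)c(C(=O)C(C)C)c(OC)cc1OC | intermediate
18 | (2R)-2-methylbutanoic acid | CC[C@@H](C)C(=O)O | starting material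
19 | (2R)-2-methylbutanoyl chloride | CC[C@@H](C)C(=O)Cl | intermediate
20 | (2R)-1-{3-[(1R)-1-[2-hydroxy-4,6-dimethoxy-3-(2-methylpropanoyl)phenyl]-6-methylheptyl]-2,4,6-trimethoxyphenyl}-2-methylbutan-1-one | CC[C@@H](C)C(=O)c1c(OC)cc(OC)c([C@H](CCCCC(C)C)c2c(O)c(C(=O)C(C)C)c(OC)cc2OC)c1OC | intermediate
21 | (2R)-1-{2,4,6-trihydroxy-3-[(1R)-6-methyl-1-[2,4,6-trihydroxy-3-(2-methylpropanoyl)phenyl]heptyl]phenyl}-2-methylbutan-1-one | CC[C@@H](C)C(=O)c1c(O)cc(O)c([C@H](CCCCC(C)C)c2c(O)c(C(=O)C(C)C)c(O)cc2O)c1O | intermediate
22 | 1-bromo-3-methylbut-2-ene | CC(C)=CCBr | starting material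
23 | (2R)-1-{2,4,6-trihydroxy-3-[(1R)-6-methyl-1-[2,4,6-trihydroxy-3-(3-methylbut-2-enyl)-5-(2-methylpropanoyl)phenyl]heptyl]-5-(3-methylbut-2-enyl)phenyl}-2-methylbutan-1-one | CC[C@@H](C)C(=O)c1c(O)c(CC=C(C)C)c(O)c([C@H](CCCCC(C)C)c2c(O)c(CC=C(C)C)c(O)c(C(=O)C(C)C)c2O)c1O | target

## Step count and least certain steps

Total: 14 steps. Longest linear sequence: 12 steps from 1 (steps 1 to 5, 7 to 10 and 12 to 14); steps 6 and 11 prepare the two side reagents.

**Step 4 (key step).** The most likely failure is slow hydride delivery or poor facial selectivity. C4 is shielded on both faces by the ortho-methoxy groups of the perpendicular ring A and on one flank by the 5-methoxy group, and a bulky ligand may keep the Cu–H bond from reaching it. Forcing the reaction could also open 1,2-reduction. The fallback sets out from 6 and gives up catalytic induction. The coumarin would be reduced without stereocontrol by electron transfer (Mg, MeOH, then acid to re-close the lactone), which does not need a reagent to approach C4 face-on, giving racemic 5,7-dimethoxy-4-(2,4,6-trimethoxyphenyl)chroman-2-one F1. F1 would be resolved by preparative chromatography on a chiral stationary phase, and the (4S)-enantiomer rejoins the route at 8.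

**Step 3.** Protodeboronation of the di-ortho-methoxy boronic acid under aqueous base may outrun transmetalation onto a hindered palladium centre, and the tosylate may hydrolyse back to 3. The fallback sets out from 4 and changes the nucleophile class. Commercial 1,3,5-trimethoxybenzene would be lithiated between two methoxy groups (n-BuLi, THF, 0 °C) and transmetalated with ZnCl2 to chloro(2,4,6-trimethoxyphenyl)zinc F2. A Negishi coupling of F2 with 4 (Pd(OAc)2, SPhos, THF, 60 °C) under anhydrous conditions would rejoin the route at 6.

**Step 10.** Escape of the acyl radical from the solvent cage would return phenol 14 (recyclable through step 9). Conversion may stall because the product absorbs the light, and secondary photolysis is possible. Recombination at the para carbon instead of the ortho carbon would not matter, since both positions become equivalent after step 13. The fallback sets out from 14 and uses ground-state chemistry that only a free phenol can undergo. Magnesium-mediated ortho-formylation (MgCl2, Et3N, paraformaldehyde, MeCN, reflux) would give 2-hydroxy-4,6-dimethoxy-3-[(1R)-6-methyl-1-(2,4,6-trimethoxyphenyl)heptyl]benzaldehyde F3. Addition of i-PrMgCl (2.5 equiv, THF, 0 °C) would give the carbinol 1-{2-hydroxy-4,6-dimethoxy-3-[(1R)-6-methyl-1-(2,4,6-trimethoxyphenyl)heptyl]phenyl}-2-methylpropan-1-ol F4, and oxidation with MnO2 (CH2Cl2, rt) rejoins the route at 17.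

**Step 13.** Three things may go wrong: incomplete cleavage of the ethers para to the ketones, epimerisation of the acyl α-carbon through a boron enolate, and acid-induced ionisation of a bridge–aryl bond. The fallback sets out from 17 and reverses the order, so that the chiral ketone never meets BBr3. Compound 17 would be demethylated first (BBr3, CH2Cl2, −78 °C to rt) to 1-{2,4,6-trihydroxy-3-[(1S)-6-methyl-1-(2,4,6-trihydroxyphenyl)heptyl]phenyl}-2-methylpropan-1-one F5. F5 would then be acylated on the unacylated, more electron-rich ring A with 19 (AlCl3, PhNO2/CH2Cl2, 0 °C to rt), rejoining the route at 21. This answers the α-epimerisation risk but not the bridge ionisation risk, which would be higher with a free phloroglucinol ring.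

**Step 14.** O-Prenylation, a second alkylation at an already substituted ring carbon (dearomatisation), incomplete double alkylation, and base-induced cleavage and recombination at the bridge are all possible with six phenols in alkali. The fallback sets out from 21 and separates C–C bond formation from the prenyl substitution pattern. Tsuji–Trost allylation (Pd(PPh3)4, allyl methyl carbonate, 2.1 equiv, THF, rt) would give the bis-allyl compound (2R)-1-{2,4,6-trihydroxy-3-[(1R)-6-methyl-1-[2,4,6-trihydroxy-3-(2-methylpropanoyl)-5-(prop-2-enyl)phenyl]heptyl]-5-(prop-2-enyl)phenyl}-2-methylbutan-1-one F6. O-Allyl ethers are re-ionised by zerovalent palladium, so material should collect as the C-allyl compound. Cross-metathesis of F6 with 2-methylbut-2-ene (second-generation Grubbs catalyst, RuCl2(=CHPh)(PCy3)(H2IMes), CH2Cl2, 40 °C) arrives at 23.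

## Further compounds

F1 | step 4 | racemic 5,7-dimethoxy-4-(2,4,6-trimethoxyphenyl)chroman-2-one | COc1cc(OC)cc(OC)c1C1CC(=O)Oc2cc(OC)cc(OC)c21
F2 | step 3 | chloro(2,4,6-trimethoxyphenyl)zinc | COc1cc(OC)c([Zn]Cl)c(OC)c1
F3 | step 10 | 2-hydroxy-4,6-dimethoxy-3-[(1R)-6-methyl-1-(2,4,6-trimethoxyphenyl)heptyl]benzaldehyde | COc1cc(OC)cc(OC)c1[C@H](CCCCC(C)C)c1c(O)c(C=O)c(OC)cc1OC
F4 | step 10 | 1-{2-hydroxy-4,6-dimethoxy-3-[(1R)-6-methyl-1-(2,4,6-trimethoxyphenyl)heptyl]phenyl}-2-methylpropan-1-ol, both carbinol epimers | COc1cc(OC)cc(OC)c1[C@H](CCCCC(C)C)c1c(O)c(C(O)C(C)C)c(OC)cc1OC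
F5 | step 13 | 1-{2,4,6-trihydroxy-3-[(1S)-6-methyl-1-(2,4,6-trihydroxyphenyl)heptyl]phenyl}-2-methylpropan-1-one | Oc1cc(O)cc(O)c1[C@H](CCCCC(C)C)c1c(O)c(C(=O)C(C)C)c(O)cc1O
F6 | step 14 | (2R)-1-{2,4,6-trihydroxy-3-[(1R)-6-methyl-1-[2,4,6-trihydroxy-3-(2-methylpropanoyl)-5-(prop-2-enyl)phenyl]heptyl]-5-(prop-2-enyl)phenyl}-2-methylbutan-1-one | CC[C@@H](C)C(=O)c1c(O)c(CC=C)c(O)c([C@H](CCCCC(C)C)c2c(O)c(CC=C)c(O)c(C(=O)C(C)C)c2O)c1O
A1 | alternative 1 | 5-ethoxy-2-[(1S)-6-methyl-1-(2,4,6-trimethoxyphenyl)heptyl]-3-(triisopropylsilyloxy)phenol | COc1cc(OC)cc(OC)c1[C@H](CCCCC(C)C)c1c(O[Si](C(C)C)(C(C)C)C(C)C)cc(OCC)cc1O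
A2 | alternative 1 | triisopropyl{[(3R)-8-methyl-3-(2,4,6-trimethoxyphenyl)non-1-yn-1-yl]oxy}silane | COc1cc(OC)cc(OC)c1[C@H](CCCCC(C)C)C#CO[Si](C(C)C)(C(C)C)C(C)C
A3 | alternative 1 | 3-ethoxycyclobut-2-en-1-one | CCOC1=CC(=O)C1
A4 | alternative 2 | ring B tris(methoxymethyl) ether of 23 | CC[C@@H](C)C(=O)c1c(O)c(CC=C(C)C)c(O)c([C@H](CCCCC(C)C)c2c(OCOC)c(CC=C(C)C)c(OCOC)c(C(=O)C(C)C)c2OCOC)c1O
A5 | alternative 2 | (2R)-1-{2,4,6-trihydroxy-3-[hydroxy[2,4,6-tris(methoxymethoxy)-3-(3-methylbut-2-enyl)-5-(2-methylpropanoyl)phenyl]methyl]-5-(3-methylbut-2-enyl)phenyl}-2-methylbutan-1-one, both carbinol epimers | CC[C@@H](C)C(=O)c1c(O)c(CC=C(C)C)c(O)c(C(O)c2c(OCOC)c(CC=C(C)C)c(OCOC)c(C(=O)C(C)C)c2OCOC)c1O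
A6 | alternative 2 | bis(5-methylhexyl)zinc | CC(C)CCCC[Zn]CCCCC(C)C
A7 | alternative 3 | 2-[(1S)-1-(2-hydroxy-4,6-dimethoxyphenyl)-6-methylheptyl]-3,5-dimethoxyphenyl 2-methylpropanoate | COc1cc(OC)c([C@H](CCCCC(C)C)c2c(OC)cc(OC)cc2OC(=O)C(C)C)c(O)c1
A8 | alternative 3 | 2,2'-(6-methylheptane-1,1-diyl)bis(3,5-dimethoxyphenol) | COc1cc(OC)c(C(CCCCC(C)C)c2c(OC)cc(OC)cc2O)c(O)c1
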